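The meeting decided that whoever repeats this run should watch the split between target and side product, not the conversion of substrate.

| setting | south-east | south-west | teal | green | blue |
|---|---|---|---|---|---|
| substrate | 0.080 M | 0.080 M | 0.080 M | 0.080 M | 0.080 M |
| coupling partner | 0.48 M | 0.92 M | 0.400 M | 0.520 M | 0.680 M |
| remark | run made earlier | run made earlier |  |  |  |
| time |  |  | 5.0 min | 5.0 min | 5.0 min |

| run | time / min | target / % | substrate / % |
|---|---|---|---|
| south-east | 0.667 | 12.9 | 80.4 |
| south-east | 1.33 | 23.5 | 64.2 |
| south-east | 2.00 | 29.8 | 52.4 |
| south-east | 3.00 | 38.1 | 38.9 |
| south-east | 4.00 | 43.5 | 29.6 |
| south-west | 0.333 | 13.0 | 83.3 |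
| south-west | 0.833 | 27.4 | 65.0 |
| south-west | 1.50 | 40.4 | 47.9 |
| south-west | 2.50 | 52.0 | 31.5 |
| south-west | 4.00 | 60.9 | 18.2 |

(standard deviation of a reading: 0.3 percentage points)



- which of the two there is more of at the end, teal (target / side product)
- which of the two there is more of at the end, green (target / side product)
- which of the two there is more of at the end, blue (target / side product)
- amount of target at the end, in percent of the substrate charged, teal
- amount of target at the end, in percent of the substrate charged, green
- amount of target at the end, in percent of the substrate charged, blue

The first speaker proposed one measure, the split S: the rate of forming target over the rate of forming side product at one moment, with side product taken as substrate neither left nor found as target. She read it from the amounts made up to the first reading of each earlier run, the one nearest the start, so it stands for the early rates taken together. This gave 1.93 in the south-east run and 3.51 in the south-west run.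

The second speaker noted that S grew 1.82-fold when the charge of coupling partner grew 1.92-fold, so he proposed dividing S by [coupling partner]. The meeting carried the mean of the two quotients, the selectivity factor 3.92 M⁻¹. On the charges, S then starts at 1.57 in teal, 2.04 in green and 2.66 in blue.

The chair objected that a flask does not stay at its start. Between 3.00 min and 4.00 min the south-east run reads S = 1.38, a drift to 0.719 of its first value. Read through the factor, that reading corresponds to [coupling partner] near 0.352 M in the south-east run, an estimated fall of 0.126 M, while the target made there by 4.00 min accounts for 0.0348 M, which is less. Whether partner goes elsewhere or the target step slows, the readings left open.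

Assuming that teal drifts as far as the south-east run did, the meeting estimated S = 1.13 late in teal, still above one, so its reckoning put target ahead in teal, green and blue, with the thinnest margin in teal.

The forecast named target in each flask, with 44 %, 50 % and 56 % for teal, green and blue, and said “Target therefore beats side product in all three runs, though least clearly at 0.40 M”.

Teal gives 42.2 % of target against 31.9 % of side product, green 49.1 % against 29.4 %, and blue 56.2 % against 26.5 %.

    substrate + coupling partner → target (k = 0.00810 M⁻¹ s⁻¹)
    substrate → side product (k = 0.00200 s⁻¹)
    2 coupling partner → homo dimer (k = 0.00200 M⁻¹ s⁻¹)

At 5.00 min in teal the target step and the side-product step consume substrate at a ratio of 1.0, and the carried factor times the coupling partner left, 62 % of its charge, gives about the same, 0.973, with homo dimer taking partner 3.5 times as fast as the target step at 1.92 min. For a neighbour of teal charged with 0.24 M of coupling partner, the carried factor gives a starting S of 0.941, below one, and at 5.0 min that neighbour holds 30.0 % of target and 36.1 % of side product.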